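**Retrosynthetic overview** (C1–C11 are the ring carbons of the target in SMILES order: C1 = CH–OAng, C2 = CH2, C3 = CH–OAc, C4 = C(Me), C5 = CH, C6 = C=O, C7 = CH=, C8 = =C(Me), C9 = CH, C10 = CH, C11 = CMe2)
1. Target ⇐ tricyclic enone with the carbonyl on C8 (MeLi addition, then oxidative 1,3-transposition puts C=O on C6 and Me on C8).
2. Cyclobutane closed last: C9 of a ring-A enol silane opens a C3–C4 epoxide at C4 (sets quaternary C4 and the C3–O centre together).
3. Seven-membered ring B ⇐ six-membered isopropenyl carbinol by a protio-semipinacol 1,2-shift (C10 migrates to the new CMe2 carbon C11): the key ring expansion.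
4. Ring A and C5/C10 ⇐ enantioselective Diels–Alder of a p-quinol silyl ether with 2-acetoxybutadiene; C1 by reagent-controlled reduction, C3 by face-selective epoxidation.
5. Building blocks: p-benzoquinone, isopropenylmagnesium bromide, methyl vinyl ketone, angelic acid. Ring order: A → B (six → seven) → cyclobutane.

Assumption: the sense of induction of the oxazaborolidinium catalyst in step 3 is taken from its usual enone model; if it proves opposite, the (3aS) catalyst is used and nothing else changes.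

**Step 1**
Reactants: 1 but-3-en-2-one (methyl vinyl ketone)
Product: 2 buta-1,3-dien-2-yl acetate
Conditions: isopropenyl acetate, 4-MeC6H4SO3H (cat.), hydroquinone (trace), 95 °C, acetone distilled off
Reagents that add atoms: isopropenyl acetate, CC(=C)OC(C)=O
Why: Acid-catalysed enol-ester exchange, driven by removal of acetone, gives the 2-acyloxy diene; no stereocentre is formed.

**Step 2**
Reactants: 3 cyclohexa-2,5-diene-1,4-dione (p-benzoquinone); 4 bromo(prop-1-en-2-yl)magnesium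
Product: 6 4-(prop-1-en-2-yl)-4-[(trimethylsilyl)oxy]cyclohexa-2,5-dien-1-one, via bromomagnesium quinol alkoxide 5 (not isolated)
Conditions: THF, −78 °C; then Me3SiCl, Et3N, −78 → 0 °C
Reagents that add atoms: chlorotrimethylsilane, C[Si](C)(C)Cl
Why: Grignard 1,2-addition to one quinone carbonyl at low temperature (p-quinol synthesis) and O-silylation of the tertiary alkoxide; the product is achiral.

**Step 3**
Reactants: 6 4-(prop-1-en-2-yl)-4-[(trimethylsilyl)oxy]cyclohexa-2,5-dien-1-one; 2 buta-1,3-dien-2-yl acetate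
Product: 7 (4aR,8R,8aS)-5-oxo-8-(prop-1-en-2-yl)-8-[(trimethylsilyl)oxy]-1,4,4a,5,8,8a-hexahydronaphthalen-2-yl acetate
Conditions: (3aR)-1-(2-methylphenyl)-3,3-diphenyltetrahydro-1H,3H-pyrrolo[1,2-c][1,3,2]oxazaborole·HN(SO2CF3)2 (20 mol %), CH2Cl2, −78 → −40 °C
Reagents that add atoms: none
Why: Catalytic enantioselective Diels–Alder reaction (cationic oxazaborolidinium on the dienone carbonyl) in which the diene CH2 next to the acetoxy carbon bonds to the β-carbon ("para" orientation), suprafacial addition gives the cis fusion, and the catalyst-controlled enone face sets C5 and C10 (4a and 8a here); the C8 epimer of 7, if formed, converges to the same product in step 4.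

**Step 4**
Reactants: 7 (4aR,8R,8aS)-5-oxo-8-(prop-1-en-2-yl)-8-[(trimethylsilyl)oxy]-1,4,4a,5,8,8a-hexahydronaphthalen-2-yl acetate
Product: 8 (4aR,9aS)-9,9-dimethyl-5,8-dioxo-4,4a,5,8,9,9a-hexahydro-1H-benzo[7]annulen-2-yl acetate
Conditions: HN(SO2CF3)2 (10 mol %), (CF3)2CHOH–CH2Cl2 1:4, −20 → 0 °C; aq. NaHCO3
Reagents that add atoms: none
Why: Proposed new method: a Brønsted-superacid protio-semipinacol ring expansion of a strain-free six-membered alkenyl carbinol, in which Markovnikov protonation of the isopropenyl group gives a tertiary cation next to the silyloxy carbon, C–O ionisation is suppressed by the γ-enone, and the C(sp3) ring carbon C10 migrates with retention in preference to the electron-poor enone β-carbon, so that loss of Me3Si+ leaves the seven-membered enedione with C11 in the ring and the cis fusion intact; the closest known reactions are the acid-catalysed protio-semipinacol expansion of strained 1-alkenylcyclobutanols and the selenonium-triggered one-carbon enlargement of β-hydroxy selenides, neither shown for an unstrained six-to-seven case with a competing vinyl migrator.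

**Step 5**
Reactants: 8 (4aR,9aS)-9,9-dimethyl-5,8-dioxo-4,4a,5,8,9,9a-hexahydro-1H-benzo[7]annulen-2-yl acetate
Product: 10 (4aR,5S,9aS)-5,9,9-trimethyl-8-oxo-4,4a,5,8,9,9a-hexahydro-1H-benzo[7]annulene-2,5-diyl diacetate, via titanium tertiary alkoxide 9 (not isolated)
Conditions: MeTi(OiPr)3, Et2O–THF, −20 → 20 °C; then Ac2O, 4-(dimethylamino)pyridine, 20 °C
Reagents that add atoms: methyltitanium triisopropoxide, C[Ti](OC(C)C)(OC(C)C)OC(C)C; acetic anhydride, CC(=O)OC(C)=O
Why: Chemoselective 1,2-carbonyl addition of the titanium reagent to the less hindered enedione carbonyl C4 (C1 is flanked by the quaternary carbon, the enol ester is untouched) from the convex face, followed by in-flask acetylation; the new carbinol centre is removed in step 6.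

**Step 6**
Reactants: 10 (4aR,5S,9aS)-5,9,9-trimethyl-8-oxo-4,4a,5,8,9,9a-hexahydro-1H-benzo[7]annulene-2,5-diyl diacetate
Product: 11 (4aR,9aS)-5,9,9-trimethyl-8-oxo-4,4a,7,8,9,9a-hexahydro-1H-benzo[7]annulen-2-yl acetate
Conditions: SmI2, tBuOH, THF, −78 °C
Reagents that add atoms: none
Why: Reductive elimination of the γ-acetoxy enone by divalent samarium gives the extended dienolate, and kinetic α-protonation delivers the β,γ-unsaturated ketone with the trisubstituted C3=C4(Me) bond; no new stereocentre.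

**Step 7**
Reactants: 11 (4aR,9aS)-5,9,9-trimethyl-8-oxo-4,4a,7,8,9,9a-hexahydro-1H-benzo[7]annulen-2-yl acetate
Product: 12 (4aR,8R,9aS)-8-hydroxy-5,9,9-trimethyl-4,4a,7,8,9,9a-hexahydro-1H-benzo[7]annulen-2-yl acetate
Conditions: (3aS)-1-methyl-3,3-diphenyltetrahydro-1H,3H-pyrrolo[1,2-c][1,3,2]oxazaborole (10 mol %), BH3·SMe2, THF, −20 °C; MeOH
Reagents that add atoms: none
Why: Corey–Bakshi–Shibata reduction: the ketone has a tert-alkyl (large) and a CH2 (small) flank, so the (3aS) catalyst gives the (R)-carbinol at C1, matched with hydride attack on the convex face anti to ring A.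

**Step 8**
Reactants: 12 (4aR,8R,9aS)-8-hydroxy-5,9,9-trimethyl-4,4a,7,8,9,9a-hexahydro-1H-benzo[7]annulen-2-yl acetate; 13 (2Z)-2-methylbut-2-enoic acid (angelic acid)
Product: 15 (4aR,8R,9aS)-2-(acetyloxy)-5,9,9-trimethyl-4,4a,7,8,9,9a-hexahydro-1H-benzo[7]annulen-8-yl (2Z)-2-methylbut-2-enoate, via angelic 2,4,6-trichlorobenzoic anhydride 14 (not isolated)
Conditions: 13, 2,4,6-Cl3C6H2COCl, Et3N, toluene, 20 °C; then 12, 75 °C
Reagents that add atoms: none
Why: Yamaguchi esterification through the mixed anhydride, the established way to acylate hindered secondary alcohols with angelic acid without Z-to-E isomerisation; C1 is retained.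

**Step 9**
Reactants: 15 (4aR,8R,9aS)-2-(acetyloxy)-5,9,9-trimethyl-4,4a,7,8,9,9a-hexahydro-1H-benzo[7]annulen-8-yl (2Z)-2-methylbut-2-enoate
Product: 16 (4aR,8R,9aS)-5,9,9-trimethyl-2-oxo-2,4a,7,8,9,9a-hexahydro-1H-benzo[7]annulen-8-yl (2Z)-2-methylbut-2-enoate
Conditions: Pd(OAc)2 (5 mol %), Ph2PCH2CH2PPh2 (5 mol %), Bu3SnOMe (20 mol %), allyl methyl carbonate, MeCN, 80 °C
Reagents that add atoms: none
Why: Tsuji dehydrogenation of an enol acetate: the tin methoxide releases the regiodefined enolate, which is passed to an allylpalladium species and undergoes β-hydride elimination towards C6, giving the ring-A cyclohexenone whose only enolisable α′ position is C9; no stereocentre is touched.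

**Step 10**
Reactants: 16 (4aR,8R,9aS)-5,9,9-trimethyl-2-oxo-2,4a,7,8,9,9a-hexahydro-1H-benzo[7]annulen-8-yl (2Z)-2-methylbut-2-enoate
Product: 17 (4aR,5S,6R,8R,9aS)-5,6-epoxy-5,9,9-trimethyl-2-oxo-2,4a,5,6,7,8,9,9a-octahydro-1H-benzo[7]annulen-8-yl (2Z)-2-methylbut-2-enoate
Conditions: 3-ClC6H4CO3H, NaHCO3, CH2Cl2, 0 °C
Reagents that add atoms: 3-chloroperbenzoic acid, OOC(=O)c1cccc(Cl)c1
Why: Prilezhaev epoxidation of the only electron-rich (trisubstituted) alkene from the convex face, anti to ring A and to the C1 ester, which sets the C3–O configuration and places the oxygen that must leave C4 opposite to C9.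

**Step 11**
Reactants: 17 (4aR,5S,6R,8R,9aS)-5,6-epoxy-5,9,9-trimethyl-2-oxo-2,4a,5,6,7,8,9,9a-octahydro-1H-benzo[7]annulen-8-yl (2Z)-2-methylbut-2-enoate
Product: 20 (1S,2S,3R,5R,7R,8R)-3-(acetyloxy)-2,6,6-trimethyl-11-oxotricyclo[5.4.0.0(2,8)]undec-9-en-5-yl (2Z)-2-methylbut-2-enoate, via ring-A enol silane 18 (not isolated), via tricyclic silyl ether 19 (not isolated)
Conditions: LiN(iPr)2, Me3SiCl, THF, −78 °C; then CH2Cl2, Me3SiOSO2CF3 (20 mol %), −78 → −40 °C; then Ac2O, −40 → 0 °C
Reagents that add atoms: acetic anhydride, CC(=O)OC(C)=O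
Why: Kinetic α′-deprotonation and silylation give the cross-conjugated enol silane, whose carbon C9 opens the Lewis-acid-activated epoxide at its tertiary carbon C4 in a 4-exo-tet Mukaiyama-type alkylation (the geometry Stork used for carbanion–epoxide cyclobutane closures) with inversion at C4 from the only face ring A can reach, so the quaternary centre, the bridgehead C9 and the retained C3–O configuration are fixed together, and the silyl ether is exchanged for acetate in the flask (the enone can no longer enolise, both flanking carbons being bridgeheads).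

**Step 12**
Reactants: 20 (1S,2S,3R,5R,7R,8R)-3-(acetyloxy)-2,6,6-trimethyl-11-oxotricyclo[5.4.0.0(2,8)]undec-9-en-5-yl (2Z)-2-methylbut-2-enoate
Product: 21 3-(acetyloxy)-11-hydroxy-2,6,6,11-tetramethyltricyclo[5.4.0.0(2,8)]undec-9-en-5-yl (2Z)-2-methylbut-2-enoate (ring stereocentres as in 20; hydroxyl on the side of the methyl-bearing C2 bridge)
Conditions: MeLi, CeCl3, THF, −78 °C
Reagents that add atoms: methyllithium, [Li]C
Why: Organocerium 1,2-addition to the enone carbonyl (the two esters survive at −78 °C) from the side of the CH bridge, away from the methyl-bearing bridge; the carbinol centre is removed in step 13.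

**Step 13**
Reactants: 21 3-(acetyloxy)-11-hydroxy-2,6,6,11-tetramethyltricyclo[5.4.0.0(2,8)]undec-9-en-5-yl (2Z)-2-methylbut-2-enoate
Product: 22 (1R,2R,3R,5R,7S,8R)-3-(acetyloxy)-2,6,6,11-tetramethyl-9-oxotricyclo[5.4.0.0(2,8)]undec-10-en-5-yl (2Z)-2-methylbut-2-enoate (target)
Conditions: C5H5NH[CrO3Cl] (pyridinium chlorochromate), 4 Å molecular sieves, CH2Cl2, 20 °C
Reagents that add atoms: pyridinium chlorochromate, c1cc[nH+]cc1.[O-][Cr](=O)(=O)Cl
Why: Dauben oxidative 1,3-transposition of the tertiary allylic alcohol through its chromate ester places the carbonyl on C6 and the methyl-bearing double bond at C7=C8 without touching any stereocentre.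

**Compound list**
1 | but-3-en-2-one (methyl vinyl ketone) | CC(=O)C=C | starting material
2 | buta-1,3-dien-2-yl acetate | CC(=O)OC(=C)C=C | intermediate
3 | cyclohexa-2,5-diene-1,4-dione (p-benzoquinone) | O=C1C=CC(=O)C=C1 | starting material
4 | bromo(prop-1-en-2-yl)magnesium | CC(=C)[Mg]Br | starting material
5 | bromomagnesium 4-oxo-1-(prop-1-en-2-yl)cyclohexa-2,5-dien-1-olate (bromomagnesium quinol alkoxide) | C=C(C)C1(O[Mg]Br)C=CC(=O)C=C1 | intermediate
6 | 4-(prop-1-en-2-yl)-4-[(trimethylsilyl)oxy]cyclohexa-2,5-dien-1-one | C=C(C)C1(O[Si](C)(C)C)C=CC(=O)C=C1 | intermediate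
7 | (4aR,8R,8aS)-5-oxo-8-(prop-1-en-2-yl)-8-[(trimethylsilyl)oxy]-1,4,4a,5,8,8a-hexahydronaphthalen-2-yl acetate | C=C(C)[C@@]1(O[Si](C)(C)C)C=CC(=O)[C@@H]2CC=C(OC(C)=O)C[C@@H]21 | intermediate
8 | (4aR,9aS)-9,9-dimethyl-5,8-dioxo-4,4a,5,8,9,9a-hexahydro-1H-benzo[7]annulen-2-yl acetate | O=C1C=CC(=O)[C@@H]2CC=C(OC(C)=O)C[C@@H]2C1(C)C | intermediate
9 | triisopropoxytitanium (4aR,5S,9aS)-2-(acetyloxy)-5,9,9-trimethyl-8-oxo-4,4a,5,8,9,9a-hexahydro-1H-benzo[7]annulen-5-olate (titanium tertiary alkoxide) | O=C1C=C[C@](C)(O[Ti](OC(C)C)(OC(C)C)OC(C)C)[C@@H]2CC=C(OC(C)=O)C[C@@H]2C1(C)C | intermediate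
10 | (4aR,5S,9aS)-5,9,9-trimethyl-8-oxo-4,4a,5,8,9,9a-hexahydro-1H-benzo[7]annulene-2,5-diyl diacetate | O=C1C=C[C@](C)(OC(C)=O)[C@@H]2CC=C(OC(C)=O)C[C@@H]2C1(C)C | intermediate
11 | (4aR,9aS)-5,9,9-trimethyl-8-oxo-4,4a,7,8,9,9a-hexahydro-1H-benzo[7]annulen-2-yl acetate | O=C1CC=C(C)[C@@H]2CC=C(OC(C)=O)C[C@@H]2C1(C)C | intermediate
12 | (4aR,8R,9aS)-8-hydroxy-5,9,9-trimethyl-4,4a,7,8,9,9a-hexahydro-1H-benzo[7]annulen-2-yl acetate | O[C@@H]1CC=C(C)[C@@H]2CC=C(OC(C)=O)C[C@@H]2C1(C)C | intermediate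
13 | (2Z)-2-methylbut-2-enoic acid (angelic acid) | C/C=C(/C)C(=O)O | starting material
14 | (2Z)-2-methylbut-2-enoic 2,4,6-trichlorobenzoic anhydride (angelic 2,4,6-trichlorobenzoic anhydride) | C/C=C(/C)C(=O)OC(=O)c1c(Cl)cc(Cl)cc1Cl | intermediate
15 | (4aR,8R,9aS)-2-(acetyloxy)-5,9,9-trimethyl-4,4a,7,8,9,9a-hexahydro-1H-benzo[7]annulen-8-yl (2Z)-2-methylbut-2-enoate | C/C=C(/C)C(=O)O[C@@H]1CC=C(C)[C@@H]2CC=C(OC(C)=O)C[C@@H]2C1(C)C | intermediate
16 | (4aR,8R,9aS)-5,9,9-trimethyl-2-oxo-2,4a,7,8,9,9a-hexahydro-1H-benzo[7]annulen-8-yl (2Z)-2-methylbut-2-enoate | C/C=C(/C)C(=O)O[C@@H]1CC=C(C)[C@@H]2C=CC(=O)C[C@@H]2C1(C)C | intermediate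
17 | (4aR,5S,6R,8R,9aS)-5,6-epoxy-5,9,9-trimethyl-2-oxo-2,4a,5,6,7,8,9,9a-octahydro-1H-benzo[7]annulen-8-yl (2Z)-2-methylbut-2-enoate | C/C=C(/C)C(=O)O[C@@H]1C[C@H]3O[C@@]3(C)[C@@H]2C=CC(=O)C[C@@H]2C1(C)C | intermediate
18 | (4aR,5S,6R,8R,9aS)-5,6-epoxy-5,9,9-trimethyl-2-[(trimethylsilyl)oxy]-4a,5,6,7,8,9-hexahydro-9aH-benzo[7]annulen-8-yl (2Z)-2-methylbut-2-enoate (ring-A enol silane) | C/C=C(/C)C(=O)O[C@@H]1C[C@H]3O[C@@]3(C)[C@@H]2C=CC(O[Si](C)(C)C)=C[C@@H]2C1(C)C | intermediate
19 | (1S,2S,3R,5R,7R,8R)-2,6,6-trimethyl-11-oxo-3-[(trimethylsilyl)oxy]tricyclo[5.4.0.0(2,8)]undec-9-en-5-yl (2Z)-2-methylbut-2-enoate (tricyclic silyl ether) | C/C=C(/C)C(=O)O[C@@H]1C[C@@H](O[Si](C)(C)C)[C@@]2(C)[C@@H]3C=CC(=O)[C@H]2[C@@H]3C1(C)C | intermediate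
20 | (1S,2S,3R,5R,7R,8R)-3-(acetyloxy)-2,6,6-trimethyl-11-oxotricyclo[5.4.0.0(2,8)]undec-9-en-5-yl (2Z)-2-methylbut-2-enoate | C/C=C(/C)C(=O)O[C@@H]1C[C@@H](OC(C)=O)[C@@]2(C)[C@@H]3C=CC(=O)[C@H]2[C@@H]3C1(C)C | intermediate
21 | 3-(acetyloxy)-11-hydroxy-2,6,6,11-tetramethyltricyclo[5.4.0.0(2,8)]undec-9-en-5-yl (2Z)-2-methylbut-2-enoate (ring stereocentres as in 20; hydroxyl on the side of the C2 bridge) | C/C=C(/C)C(=O)O[C@@H]1C[C@@H](OC(C)=O)[C@@]2(C)[C@@H]3C=C[C@](C)(O)[C@H]2[C@@H]3C1(C)C | intermediate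
22 | (1R,2R,3R,5R,7S,8R)-3-(acetyloxy)-2,6,6,11-tetramethyl-9-oxotricyclo[5.4.0.0(2,8)]undec-10-en-5-yl (2Z)-2-methylbut-2-enoate (CNP0260482.1) | C/C=C(/C)C(=O)O[C@@H]1C[C@@H](OC(C)=O)[C@@]2(C)[C@@H]3C(=O)C=C(C)[C@H]2[C@@H]3C1(C)C | target

**Totals**
Total step count: 13. Longest linear sequence: 12 steps (3 → 22, steps 2–13); step 1 is a one-step side branch.

**Three steps most likely to fail**

Step 4 (the proposed new ring expansion). Risks are capture of the tertiary cation by the enol acetate of ring A, epimerisation at C5 under acid, and an untested migratory preference. The fallback is the selenonium-triggered one-carbon ring enlargement of β-hydroxy selenides, which is established for cyclohexanone to 2,2-dimethylcycloheptanone with migration of the more substituted carbon. It sets out from 3. 2-Lithio-2-(methylselanyl)propane (from 2,2-bis(methylselanyl)propane and BuLi, THF, −78 °C) adds 1,2 to give lithium 1-[2-(methylselanyl)propan-2-yl]-4-oxocyclohexa-2,5-dien-1-olate F1. This is silylated in the same flask with Me3SiCl to 4-[2-(methylselanyl)propan-2-yl]-4-[(trimethylsilyl)oxy]cyclohexa-2,5-dien-1-one F2. The Diels–Alder reaction of step 3 with 2 then gives (4aR,8R,8aS)-8-[2-(methylselanyl)propan-2-yl]-5-oxo-8-[(trimethylsilyl)oxy]-1,4,4a,5,8,8a-hexahydronaphthalen-2-yl acetate F3. Se-methylation of F3 with MeOSO2CF3 in CH2Cl2 (−78 → 0 °C) makes dimethyl selenide the leaving group, so C10 migrates without any Brønsted acid, and the fallback comes back to the route at 8.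

Step 11 (cyclobutane closure). A four-membered ring is formed at a tertiary epoxide carbon; acid-induced rearrangement of the epoxide to a ketone or an allylic alcohol can compete. The fallback replaces the epoxide by a tertiary bromide with a participating neighbouring acetate and sets out from 17. Acetyl bromide in CH2Cl2 at −78 °C opens the epoxide at C4 with inversion to give (2Z)-2-methylbut-2-enoic ester 6-(acetyloxy)-5-bromo-5,9,9-trimethyl-2-oxo-2,4a,5,6,7,8,9,9a-octahydro-1H-benzo[7]annulen-8-yl (2Z)-2-methylbut-2-enoate F4 (bromide trans to the acetate). LiN(iPr)2 and Me3SiCl at −78 °C give its ring-A enol silane, 6-(acetyloxy)-5-bromo-5,9,9-trimethyl-2-[(trimethylsilyl)oxy]-4a,5,6,7,8,9-hexahydro-9aH-benzo[7]annulen-8-yl (2Z)-2-methylbut-2-enoate F5. AgOSO2CF3 in CH2Cl2 at −78 °C removes bromide, the acetate closes to a 1,3-dioxolan-2-ylium ion on the face away from ring A, and C9 attacks C4 from the ring-A face, so the acetate ends on C3 with the required configuration; the fallback comes back to the route at 20.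

Step 3 (enantioselective Diels–Alder). The dienophile class (a 4-alkenyl-4-silyloxy dienone) and the 2-acyloxy diene are an untested pairing for this catalyst, and the dienone may undergo dienone–phenol rearrangement. The fallback gives up asymmetric catalysis for resolution and sets out from 6 and 2. Me2AlCl-promoted (or thermal) Diels–Alder reaction gives racemic 7, and preparative chromatography on a chiral stationary phase with supercritical CO2 separates 7 from its enantiomer (4aS,8S,8aR)-5-oxo-8-(prop-1-en-2-yl)-8-[(trimethylsilyl)oxy]-1,4,4a,5,8,8a-hexahydronaphthalen-2-yl acetate F6, which is discarded; the fallback comes back to the route at 7.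

**Further compounds**
F1 | step 4 | lithium 1-[2-(methylselanyl)propan-2-yl]-4-oxocyclohexa-2,5-dien-1-olate | C[Se]C(C)(C)C1(O[Li])C=CC(=O)C=C1
F2 | step 4 | 4-[2-(methylselanyl)propan-2-yl]-4-[(trimethylsilyl)oxy]cyclohexa-2,5-dien-1-one | C[Se]C(C)(C)C1(O[Si](C)(C)C)C=CC(=O)C=C1
F3 | step 4 | (4aR,8R,8aS)-8-[2-(methylselanyl)propan-2-yl]-5-oxo-8-[(trimethylsilyl)oxy]-1,4,4a,5,8,8a-hexahydronaphthalen-2-yl acetate | C[Se]C(C)(C)[C@@]1(O[Si](C)(C)C)C=CC(=O)[C@@H]2CC=C(OC(C)=O)C[C@@H]21
F4 | step 11 | 6-(acetyloxy)-5-bromo-5,9,9-trimethyl-2-oxo-2,4a,5,6,7,8,9,9a-octahydro-1H-benzo[7]annulen-8-yl (2Z)-2-methylbut-2-enoate (bromide trans to acetate) | C/C=C(/C)C(=O)O[C@@H]1C[C@@H](OC(C)=O)[C@](C)(Br)[C@@H]2C=CC(=O)C[C@@H]2C1(C)C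
F5 | step 11 | 6-(acetyloxy)-5-bromo-5,9,9-trimethyl-2-[(trimethylsilyl)oxy]-4a,5,6,7,8,9-hexahydro-9aH-benzo[7]annulen-8-yl (2Z)-2-methylbut-2-enoate | C/C=C(/C)C(=O)O[C@@H]1C[C@@H](OC(C)=O)[C@](C)(Br)[C@@H]2C=CC(O[Si](C)(C)C)=C[C@@H]2C1(C)C
F6 | step 3 | (4aS,8S,8aR)-5-oxo-8-(prop-1-en-2-yl)-8-[(trimethylsilyl)oxy]-1,4,4a,5,8,8a-hexahydronaphthalen-2-yl acetate | C=C(C)[C@]1(O[Si](C)(C)C)C=CC(=O)[C@H]2CC=C(OC(C)=O)C[C@H]21
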